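At early times starting material falls alike in percent at 41 mM and 82 mM, 92.3% against 92.4% after 0.417 min, and at 2.00 min the violet run, with half of green's partner, holds 73.1% against 71.5%, while its target stands lower than green's, 8.4% against 12.6%.

| setting | green | violet | ochre | amber | gamma | alpha | theta |
|---|---|---|---|---|---|---|---|
| starting material | 41 mM | 41 mM | 41 mM | 82 mM | 41 mM (fed, over 4.0 min) | 41 mM | 41 mM |
| partner | 32.8 mM | 16 mM | 25 mM | 32.8 mM | 32.8 mM | 32.8 mM (fed, over 4.0 min) | 32.8 mM |
| remark | run made earlier | run made earlier | run made earlier | run made earlier | all else is in the flask from the start; the feed brings no volume worth counting | all else is in the flask from the start; the feed brings no volume worth counting | everything together at the start |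
| time |  |  |  |  | 5.0 min | 5.0 min | 5.0 min |

| run | time / min | target / % | starting material / % |
|---|---|---|---|
| green | 0.417 | 0.4 | 92.3 |
| green | 1.00 | 5.0 | 83.9 |
| green | 2.00 | 12.6 | 71.5 |
| green | 3.00 | 20.6 | 61.8 |
| violet | 0.417 | 1.6 | 92.6 |
| violet | 1.00 | 2.6 | 84.1 |
| violet | 2.00 | 8.4 | 73.1 |
| violet | 5.00 | 19.7 | 52.9 |
| ochre | 0.667 | 2.4 | 88.9 |
| ochre | 2.00 | 10.7 | 73.2 |
| ochre | 3.00 | 16.8 | 63.5 |
| ochre | 5.00 | 25.7 | 48.8 |
| amber | 0.417 | 1.7 | 92.4 |
| amber | 1.00 | 4.0 | 83.5 |
| amber | 2.00 | 13.0 | 72.1 |
| amber | 5.00 | 25.0 | 50.2 |

(scatter of a reading: 0.5 percentage points)

- what was read earlier has a scatter of 0.5 percentage points, one standard deviation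
- steps under discussion: target <-> isomer of the product; starting material <-> open intermediate; open intermediate + second intermediate -> target; partner -> second intermediate

- which flask leads in amount of target, in percent of the starting material charged ("all alike" within 1.5 percentage points) (gamma / alpha / theta / all alike)
- how much target is there at the end, in percent of the starting material charged: gamma
- how much target is there at the end, in percent of the starting material charged: alpha
- how much target is there at the end, in percent of the starting material charged: theta

I carry one quantity. Green at 3.00 min has lost 38.2% of its starting material and holds 20.6% target, which gives φ = 53.9%, the target share (the selectivity): target standing per starting material gone. The same reading gives a first-order pace of loss, k = 0.160 min⁻¹, so theta, which is green read on, loses 55.2% by 5.0 min and holds 29.7% target.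

Two views part over the fed flasks. The clock view says a steady feed arrives on average 2.00 min late, so gamma and alpha are both green read at 3.00 min, with 20.6% target. The opening view accepts this for gamma, but says that alpha's starting material stands in the flask from the start and opens without waiting for partner, so alpha matches theta at 29.7%. I hold the opening view and name theta, with alpha beside it. The forecast, close to this but with its own figures, gives gamma 20.5%, alpha 29%, theta 31%: “Theta leads narrowly”.

The flasks give gamma 19.5%, alpha 25.7% and theta 29.8%, so theta leads. Alpha falls 4 percentage points below the opening view and stands 5.1 points above the clock view, whose region is gamma, where it misses by 1.1 points.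

    target ⇌ isomer of the product (K = 0.490, k = 0.0270 s⁻¹)
    starting material ⇌ open intermediate (K = 0.600, k = 0.00330 s⁻¹)
    open intermediate + second intermediate → target (k = 0.750 M⁻¹ s⁻¹)
    partner → second intermediate (k = 0.0430 s⁻¹)

Alpha keeps 52% starting material against theta's 47%, and φ on alpha's loss gives 25.9% target beside the flask's 25.7%. In theta, target and isomer of the product relax by their own step, both ways together, with a half-life of 0.141 min, short against 5.0 min, and theta holds 14.0% isomer beside 29.8% target at the end.

For theta left until 8.0 min, the pace leaves 27.8% starting material and φ gives 38.9% target. The computed flask holds 32.7% starting material and 39.4% target.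

All runs come from a simulation with constants of no real substance; noise was put on by code.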